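The runs stem from a simulated flask on assumed constants; noise was put on by code.

Z is a conserved budget: each unit charged stays unspent, pays for one D made or, if the loss of D also draws on Z, pays for one D lost. The reckoning here commits to that second draw as an assumption.

| setting | elm | flask |
|---|---|---|
| E | 0.11 M | 0.11 M |
| Z | 0.121 M | 0.121 M |
| Q | 0.044 M | 0.0220 M |
| remark | run made earlier |  |
| time |  | 10 d |
| volume of the second phase over the first |  | 0.25 |

elm run (percent of the E charged)

| time / h | D / % | E / % |
|---|---|---|
| 1.50 | 7.0 | 81.1 |
| 5.00 | 21.0 | 49.7 |
| 8.00 | 26.9 | 34.5 |
| 12.0 | 28.6 | 22.1 |
| 20.0 | 25.6 | 10.6 |
| 25.0 | 22.7 | 7.7 |

(scatter of a reading: 0.5 percentage points)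

- in the second phase: Z; everything else is in the first
- charges count per volume of the first phase; a concentration in a rate is the amount of a species over the volume of its own phase; every rate counts per litre of the first phase
- the earlier runs were read with a standard deviation of 0.5 percentage points
- the earlier runs hold the two phases in the same ratio of volumes as the flask asked about
- no earlier run changes the charge of Q; that part of a forecast is a guess

* amount of D at 10 d, in percent of the E charged
* the change that raises the amount of D at 10 d, in percent of the E charged most ("none" if none brings more than 2 percentage points) (Wednesday's / Friday's / none)
* amount of D at 10 d, in percent of the E charged, after Wednesday's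

- Wednesday's: doubling the amount of Z, all else as stated
- Friday's: doubling the transfer coefficient of Z, all else as stated

The elm run has the E and Z of the flask and twice its Q, and its readings cover the first 25.0 h. In the first instants E falls with a constant of 0.140 /h, and between the last readings with 0.0639 /h, a smaller constant. A straight line against the fraction of E left splits this into a waste of 0.0930 /h per whole charge, which fades with E, and a pseudo-first-order 0.0554 /h taken as the path through Z; the halved Q is a guess inside this line. So waste leads at the start, and the Z path takes over once E stands below 59.6% of its charge. Followed down to no E, the waste takes 41.3%.

In the middle, D peaks in the elm run as a reading of 28.6% at 12.0 h, and from there the loss of D outruns its making. The end lies at ten times the last reading, and Z is taken as spent by then. The budget is 110% of the E charged. The share that reaches Z is paid once and the D lost is paid again, so the D remainder, twice the share of E not wasted minus the Z budget, is 7.39%. Wednesday's, doubling the amount of Z, gives a budget of 220%, which exceeds the 117% that a double draw can take, so its remainder in this reckoning is nil. Friday's, doubling the transfer coefficient of Z, keeps the budget and should win E back from waste, at two points of D per point of share, so the reckoning picks Friday's.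

The forecast says 0.5%, best none, and 0.1% after Wednesday's, holding that “the loss looks first-order and free of Z”. The reckoning here differs from it on the first two answers.

The flask gives 12.4%, best Friday's with a gain of 10 percentage points, and 0% after Wednesday's. D stands at 12.5% at 5.00 d, with Z down to 0.0521% of its charge, and at 12.4% after 100 d. With the simulated waste in G and L and the E left, together 38.8%, the D remainder becomes 12.4%.

    X ⇌ Z, rate k1*([X] - [Z]/K1) per volume of the first phase (partition coefficient = 1.70, kL = 0.0320 /h)
    E + Q → G (k = 0.150 /M/h)
    E + X → D (k = 13.0 /M/h)
    X + D → J (k = 9.80 /M/h)
    2 E → L (k = 0.390 /M/h)

A neighbour flask charges 0.028 M of E, so its budget is 432% of its E. Even with no waste its D remainder is −232%, below zero, so no D is expected. The computed neighbour flask holds D 0%, J 91.5%, and Z 17.2% of its own charge at 10.0 d.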